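**Plan**

- The target is read as (3R,5S,8S,9R,10S) in labdane numbering: a trans-decalin with equatorial 3-OH, equatorial 8-CHO (C17), and a C9 chain (C11–C16) cis to the C10 methyl that ends in a (Z)-3-methyl enoate.
- Cuts, in retrosynthetic order: C12–C13 (alkylborane plus methyl (Z)-3-iodobut-2-enoate) and C11=C12 (methylenation of a C11 aldehyde); then, with C6=C7 placed in ring B, the ring bonds C5–C10 and C8–C9; then C6–C7, C5=C6 and C3–C4 of the open chain.
- Enabling feature: ring B carries the four contiguous stereocentres C5, C10, C9 and C8, so it is a Diels–Alder cyclohexene once C6=C7 is present. C11 on C9 is cis to the C10 methyl, as in an (E)-3-methylalk-2-enal, and C1–C4 of ring A is a four-carbon tether whose C4 gem-dimethyl sits at the diene.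
- Forward: methyl geranate is cut to its C3 aldehyde and extended to an acyclic (E,E,E)-trienal; one intramolecular Diels–Alder step closes rings A and B together; C6=C7 is then saturated, the side chain completed, C17 oxidised and C8 epimerised.
- Stereochemistry: C3 comes from an enantioselective iridium-catalysed tert-prenylation; C5, C9 and C10 (and C8 provisionally) from the cycloaddition, relayed from C3 and the alkene geometries; C8 is finally set by thermodynamic epimerisation; the Z-enoate by a stereoretentive coupling.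

Key step: step 9

Assumption: in step 2 the sense of induction is fixed by the ligand antipode; (R)-SEGPHOS is written on the assumption that it gives the 6R carbinol, and the mirror-image ligand is used if the sense is the opposite.
Abbreviation and numbering: TBS = tert-butyldimethylsilyl; ring atoms are called C1–C20 in labdane numbering.

**Step 1**
Reactants: 1 methyl geranate
Product: 3 methyl (2E)-3-methyl-6-oxohex-2-enoate, via vicinal diol 2 (not isolated)
Conditions: OsO4 (2 mol%), NaIO4 (4 equiv), 2,6-lutidine (2 equiv), 1,4-dioxane/H2O 3:1, rt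
Reagents that add atoms: osmium tetroxide, O=[Os](=O)(=O)=O (delivers the diol oxygens, one of which stays as the aldehyde oxygen); sodium periodate NaIO4, [Na+].[O-]I(=O)(=O)=O (regenerates OsO4, net oxygen source)
Why: Lemieux–Johnson cleavage: electrophilic OsO4 should dihydroxylate the isolated, electron-rich C6=C7 bond well before the ester-conjugated C2=C3 bond, and periodate cleaves diol 2 as it forms, so the E-enoate passes through unchanged and no stereocentre is created.

**Step 2**
Reactants: 3 methyl (2E)-3-methyl-6-oxohex-2-enoate; 4 3-methylbuta-1,2-diene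
Product: 5 methyl (2E,6R)-6-hydroxy-3,7,7-trimethylnona-2,8-dienoate
Conditions: preformed (π-allyl)iridium C,O-benzoate catalyst from [Ir(cod)Cl]2, (R)-SEGPHOS, 4-cyano-3-nitrobenzoic acid and allyl acetate (5 mol%), i-PrOH (2 equiv), toluene, 50 °C, sealed tube
Reagents that add atoms: none
Why: Transfer-hydrogenative carbonyl tert-prenylation: isopropanol supplies hydride, hydrometallation of the allene gives a 1,1-dimethylallyl–iridium species that adds to the aldehyde through a closed chair transition state at its substituted terminus, and the chiral diphosphine/C,O-benzoate ligand sphere selects the aldehyde face, which should set the 6R carbinol (C3 of the target).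

**Step 3**
Reactants: 5 methyl (2E,6R)-6-hydroxy-3,7,7-trimethylnona-2,8-dienoate
Product: 6 methyl (2E,6R)-6-(TBSO)-3,7,7-trimethylnona-2,8-dienoate
Conditions: TBSOTf (1.3 equiv), 2,6-lutidine (2 equiv), CH2Cl2, −78 → 0 °C
Reagents that add atoms: tert-butyldimethylsilyl trifluoromethanesulfonate, CC(C)(C)[Si](C)(C)OS(=O)(=O)C(F)(F)F
Why: Silylation of a hindered neopentyl-type secondary alcohol needs the silyl triflate; the stereocentre is not touched.

**Step 4**
Reactants: 6 methyl (2E,6R)-6-(TBSO)-3,7,7-trimethylnona-2,8-dienoate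
Product: 8 methyl (2E,6R)-6-(TBSO)-3,7,7-trimethyl-8-oxooct-2-enoate, via vicinal diol 7 (not isolated)
Conditions: OsO4 (2 mol%), NaIO4 (4 equiv), 2,6-lutidine (2 equiv), 1,4-dioxane/H2O 3:1, rt
Reagents that add atoms: osmium tetroxide, O=[Os](=O)(=O)=O (delivers the diol oxygens, one of which stays as the aldehyde oxygen); sodium periodate NaIO4, [Na+].[O-]I(=O)(=O)=O (regenerates OsO4, net oxygen source)
Why: Lemieux–Johnson cleavage: the monosubstituted vinyl group should be osmylated ahead of the electron-poor trisubstituted enoate, and the aldehyde formed is quaternary at its α-carbon, so nothing can epimerise.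

**Step 5**
Reactants: 8 methyl (2E,6R)-6-(TBSO)-3,7,7-trimethyl-8-oxooct-2-enoate
Product: 9 methyl (2E,6R,8E)-6-(TBSO)-9-iodo-3,7,7-trimethylnona-2,8-dienoate
Conditions: CrCl2 (6 equiv), CHI3 (2 equiv), THF, 0 °C → rt
Reagents that add atoms: iodoform, IC(I)I
Why: Takai olefination: the geminal dichromium reagent from iodoform adds to the aldehyde and eliminates to the iodoalkene, and with an α-quaternary aldehyde the E isomer should dominate strongly; the enoate and silyl ether are inert to CrCl2.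

**Step 6**
Reactants: 9 methyl (2E,6R,8E)-6-(TBSO)-9-iodo-3,7,7-trimethylnona-2,8-dienoate; 10 (E)-tert-butyldimethyl{[3-(4,4,5,5-tetramethyl-1,3,2-dioxaborolan-2-yl)prop-2-en-1-yl]oxy}silane
Product: 11 methyl (2E,6R,8E,10E)-6,12-bis(TBSO)-3,7,7-trimethyldodeca-2,8,10-trienoate
Conditions: Pd(dppf)Cl2 (5 mol%), K3PO4 (3 equiv), THF/H2O 10:1, 40 °C
Reagents that add atoms: none
Why: Suzuki–Miyaura alkenyl–alkenyl coupling proceeds with retention at both partners, so the (E,E)-diene C5=C6–C7=C8 should form with defined geometry; the mild phosphate base spares the methyl ester.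

**Step 7**
Reactants: 11 methyl (2E,6R,8E,10E)-6,12-bis(TBSO)-3,7,7-trimethyldodeca-2,8,10-trienoate
Product: 12 (2E,6R,8E,10E)-6,12-bis(TBSO)-3,7,7-trimethyldodeca-2,8,10-trien-1-ol
Conditions: i-Bu2AlH (2.5 equiv), CH2Cl2, −78 °C; aq. KNaC4H4O6 (potassium sodium tartrate) work-up
Reagents that add atoms: none
Why: 1,2-Reduction of the enoate by i-Bu2AlH gives the allylic alcohol with the E geometry kept; diene and silyl ethers do not react.

**Step 8**
Reactants: 12 (2E,6R,8E,10E)-6,12-bis(TBSO)-3,7,7-trimethyldodeca-2,8,10-trien-1-ol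
Product: 13 (2E,6R,8E,10E)-6,12-bis(TBSO)-3,7,7-trimethyldodeca-2,8,10-trienal
Conditions: activated MnO2 (15 equiv), CH2Cl2, rt
Reagents that add atoms: none
Why: Allylic oxidation with MnO2 is selective for the allylic alcohol and should give the (E)-enal, a far better dienophile than the ester, without touching the silyl ethers.

**Step 9**
Reactants: 13 (2E,6R,8E,10E)-6,12-bis(TBSO)-3,7,7-trimethyldodeca-2,8,10-trienal
Product: 14 (1R,2R,4aS,6R,8aR)-6-(TBSO)-2-[(TBSO)methyl]-5,5,8a-trimethyl-1,2,4a,5,6,7,8,8a-octahydronaphthalene-1-carbaldehyde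
Conditions: Me2AlCl (1.1 equiv, promoter), CH2Cl2 (0.01 M), −78 → −20 °C
Reagents that add atoms: none
Why: Me2AlCl bound to the formyl oxygen lowers the LUMO of the (E)-enal, whose C9=C10 bond adds suprafacially, in a concerted but asynchronous [4+2] cycloaddition, to the s-cis (E,E)-diene C5=C6–C7=C8, forming C5–C10 and C8–C9; the closest known reaction type is the Lewis-acid-promoted intramolecular Diels–Alder reaction of (E,E,E)-2,8,10-trienals to trans-fused octalin carbaldehydes. Ring B closes as the cyclohexene of the cycloaddition, and ring A closes in the same event as a six-membered carbocycle through the four-carbon tether C1–C4, held as a chair between the dienophile β-carbon C10 and the diene terminus C5 (fused mode). The E geometry of the enal fixes formyl C11 cis to the C10 methyl, the carbonyl-endo transition state puts the tether anti to the formyl group and so gives the trans ring fusion at C5, and the E geometry of C7=C8 then places the silyloxymethyl group at C8 cis to C11, that is axial. The absolute sense at all four new centres is relayed from C3: with the silyloxy group equatorial on the chair tether only one diene face can reach the dienophile. The step therefore needs endo over exo selectivity and diene-face selectivity; the first should be secured by the aluminium-complexed formyl group at low temperature, the second by the equatorial preference of the bulky OTBS group beside the C4 gem-dimethyl unit, which also favours the folded, reactive conformer.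

**Step 10**
Reactants: 14 (1R,2R,4aS,6R,8aR)-6-(TBSO)-2-[(TBSO)methyl]-5,5,8a-trimethyl-1,2,4a,5,6,7,8,8a-octahydronaphthalene-1-carbaldehyde
Product: 15 (1R,2R,4aS,6R,8aR)-6-(TBSO)-2-[(TBSO)methyl]-5,5,8a-trimethyldecahydronaphthalene-1-carbaldehyde
Conditions: H2 (1 atm), 10% Pd/C, EtOAc, rt
Reagents that add atoms: none
Why: Heterogeneous hydrogenation should saturate the cis-disubstituted C6=C7 bond while the hindered aliphatic aldehyde and the silyl ethers stay intact; no stereocentre is formed.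

**Step 11**
Reactants: 15 (1R,2R,4aS,6R,8aR)-6-(TBSO)-2-[(TBSO)methyl]-5,5,8a-trimethyldecahydronaphthalene-1-carbaldehyde
Product: 16 (1R,2R,4aS,6R,8aS)-6-(TBSO)-2-[(TBSO)methyl]-1-ethenyl-5,5,8a-trimethyldecahydronaphthalene
Conditions: Ph3PCH3Br (3 equiv), KN(SiMe3)2 (2.8 equiv), THF, 0 °C; then 15, 0 °C → rt
Reagents that add atoms: methyltriphenylphosphonium bromide, C[P+](c1ccccc1)(c1ccccc1)c1ccccc1.[Br-]
Why: Wittig methylenation with the small unstabilised ylide reaches the hindered formyl group, and C9 already holds its more stable equatorial substituent, so the basic ylide has no driving force to epimerise it.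

**Step 12**
Reactants: 17 methyl but-2-ynoate
Product: 18 methyl (2Z)-3-iodobut-2-enoate
Conditions: NaI (1.6 equiv), AcOH, 115 °C
Reagents that add atoms: sodium iodide, [Na+].[I-]
Why: Conjugate hydroiodination of the ynoate proceeds by anti addition of iodide and a proton, which should give the Z isomer with iodine cis to the ester.

**Step 13**
Reactants: 16 (1R,2R,4aS,6R,8aS)-6-(TBSO)-2-[(TBSO)methyl]-1-ethenyl-5,5,8a-trimethyldecahydronaphthalene; 18 methyl (2Z)-3-iodobut-2-enoate
Product: 20 methyl (2Z)-5-{(1R,2R,4aS,6R,8aS)-6-(TBSO)-2-[(TBSO)methyl]-5,5,8a-trimethyldecahydronaphthalen-1-yl}-3-methylpent-2-enoate, via alkylborane 19 (not isolated)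
Conditions: 9-BBN (1.5 equiv), THF, 0 → 50 °C; then 18 (1.3 equiv), Pd(dppf)Cl2 (5 mol%), AsPh3 (10 mol%), aq. K3PO4 (3 equiv), DMF, rt
Reagents that add atoms: 9-borabicyclo[3.3.1]nonane (9-BBN), B1C2CCCC1CCC2 (its boron unit is carried in 19 only and is lost on coupling)
Why: Anti-Markovnikov hydroboration of the terminal vinyl group followed by B-alkyl Suzuki–Miyaura coupling forms C12–C13, and since oxidative addition and reductive elimination retain the geometry of the iodoenoate, the chain should end cis to the ester (Z).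

**Step 14**
Reactants: 20 methyl (2Z)-5-{(1R,2R,4aS,6R,8aS)-6-(TBSO)-2-[(TBSO)methyl]-5,5,8a-trimethyldecahydronaphthalen-1-yl}-3-methylpent-2-enoate
Product: 21 methyl (2Z)-5-[(1R,2R,4aS,6R,8aS)-6-hydroxy-2-(hydroxymethyl)-5,5,8a-trimethyldecahydronaphthalen-1-yl]-3-methylpent-2-enoate
Conditions: HF (48% aq.), MeCN, 0 °C → rt
Reagents that add atoms: none
Why: Acidic fluoride desilylation removes both the primary and the hindered secondary silyl ether, and the Z-enoate and all stereocentres are stable to these conditions.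

**Step 15**
Reactants: 21 methyl (2Z)-5-[(1R,2R,4aS,6R,8aS)-6-hydroxy-2-(hydroxymethyl)-5,5,8a-trimethyldecahydronaphthalen-1-yl]-3-methylpent-2-enoate
Product: 22 methyl (2Z)-5-[(1R,2R,4aS,6R,8aS)-2-formyl-6-hydroxy-5,5,8a-trimethyldecahydronaphthalen-1-yl]-3-methylpent-2-enoate
Conditions: TEMPO (0.2 equiv), PhI(OAc)2 (1.2 equiv), CH2Cl2, rt
Reagents that add atoms: none
Why: Nitroxyl (oxoammonium) oxidation strongly prefers primary over hindered secondary alcohols, so C17 should go to the aldehyde while the C3 carbinol beside the gem-dimethyl group stays untouched.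

**Step 16**
Reactants: 22 methyl (2Z)-5-[(1R,2R,4aS,6R,8aS)-2-formyl-6-hydroxy-5,5,8a-trimethyldecahydronaphthalen-1-yl]-3-methylpent-2-enoate
Product: 23 methyl (2Z)-5-[(1R,2S,4aS,6R,8aS)-2-formyl-6-hydroxy-5,5,8a-trimethyldecahydronaphthalen-1-yl]-3-methylpent-2-enoate (CNP0188570.1)
Conditions: DBU (0.5 equiv), CH2Cl2, rt
Reagents that add atoms: none
Why: Base-mediated enolisation and reprotonation epimerises C8 under thermodynamic control, moving the formyl group from the axial position, syn to the axial C10 methyl, to the equatorial one; C9 is not enolisable and the hindered β,β-disubstituted enoate should not be attacked by this mild base.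

**Compound list**

1 | methyl geranate, methyl (2E)-3,7-dimethylocta-2,6-dienoate | COC(=O)/C=C(\C)CCC=C(C)C | starting material
2 | methyl (2E)-6,7-dihydroxy-3,7-dimethyloct-2-enoate (racemic) | COC(=O)/C=C(\C)CCC(O)C(C)(C)O | intermediate (not isolated)
3 | methyl (2E)-3-methyl-6-oxohex-2-enoate | COC(=O)/C=C(\C)CCC=O | intermediate
4 | 3-methylbuta-1,2-diene | CC(C)=C=C | starting material
5 | methyl (2E,6R)-6-hydroxy-3,7,7-trimethylnona-2,8-dienoate | COC(=O)/C=C(\C)CC[C@@H](O)C(C)(C)C=C | intermediate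
6 | methyl (2E,6R)-6-(TBSO)-3,7,7-trimethylnona-2,8-dienoate | COC(=O)/C=C(\C)CC[C@@H](O[Si](C)(C)C(C)(C)C)C(C)(C)C=C | intermediate
7 | methyl (2E,6R)-6-(TBSO)-8,9-dihydroxy-3,7,7-trimethylnon-2-enoate (both C8 epimers) | COC(=O)/C=C(\C)CC[C@@H](O[Si](C)(C)C(C)(C)C)C(C)(C)C(O)CO | intermediate (not isolated)
8 | methyl (2E,6R)-6-(TBSO)-3,7,7-trimethyl-8-oxooct-2-enoate | COC(=O)/C=C(\C)CC[C@@H](O[Si](C)(C)C(C)(C)C)C(C)(C)C=O | intermediate
9 | methyl (2E,6R,8E)-6-(TBSO)-9-iodo-3,7,7-trimethylnona-2,8-dienoate | COC(=O)/C=C(\C)CC[C@@H](O[Si](C)(C)C(C)(C)C)C(C)(C)/C=C/I | intermediate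
10 | (E)-tert-butyldimethyl{[3-(4,4,5,5-tetramethyl-1,3,2-dioxaborolan-2-yl)prop-2-en-1-yl]oxy}silane | CC(C)(C)[Si](C)(C)OC/C=C/B1OC(C)(C)C(C)(C)O1 | starting material
11 | methyl (2E,6R,8E,10E)-6,12-bis(TBSO)-3,7,7-trimethyldodeca-2,8,10-trienoate | COC(=O)/C=C(\C)CC[C@@H](O[Si](C)(C)C(C)(C)C)C(C)(C)/C=C/C=C/CO[Si](C)(C)C(C)(C)C | intermediate
12 | (2E,6R,8E,10E)-6,12-bis(TBSO)-3,7,7-trimethyldodeca-2,8,10-trien-1-ol | OC/C=C(\C)CC[C@@H](O[Si](C)(C)C(C)(C)C)C(C)(C)/C=C/C=C/CO[Si](C)(C)C(C)(C)C | intermediate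
13 | (2E,6R,8E,10E)-6,12-bis(TBSO)-3,7,7-trimethyldodeca-2,8,10-trienal | O=C/C=C(\C)CC[C@@H](O[Si](C)(C)C(C)(C)C)C(C)(C)/C=C/C=C/CO[Si](C)(C)C(C)(C)C | intermediate
14 | (1R,2R,4aS,6R,8aR)-6-(TBSO)-2-[(TBSO)methyl]-5,5,8a-trimethyl-1,2,4a,5,6,7,8,8a-octahydronaphthalene-1-carbaldehyde | O=C[C@@H]1[C@H](CO[Si](C)(C)C(C)(C)C)C=C[C@@H]2C(C)(C)[C@H](O[Si](C)(C)C(C)(C)C)CC[C@@]12C | intermediate
15 | (1R,2R,4aS,6R,8aR)-6-(TBSO)-2-[(TBSO)methyl]-5,5,8a-trimethyldecahydronaphthalene-1-carbaldehyde | O=C[C@@H]1[C@H](CO[Si](C)(C)C(C)(C)C)CC[C@@H]2C(C)(C)[C@H](O[Si](C)(C)C(C)(C)C)CC[C@@]12C | intermediate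
16 | (1R,2R,4aS,6R,8aS)-6-(TBSO)-2-[(TBSO)methyl]-1-ethenyl-5,5,8a-trimethyldecahydronaphthalene | C=C[C@@H]1[C@H](CO[Si](C)(C)C(C)(C)C)CC[C@@H]2C(C)(C)[C@H](O[Si](C)(C)C(C)(C)C)CC[C@@]12C | intermediate
17 | methyl but-2-ynoate | CC#CC(=O)OC | starting material
18 | methyl (2Z)-3-iodobut-2-enoate | COC(=O)/C=C(/C)I | intermediate
19 | 9-{2-[(1R,2R,4aS,6R,8aS)-6-(TBSO)-2-[(TBSO)methyl]-5,5,8a-trimethyldecahydronaphthalen-1-yl]ethyl}-9-borabicyclo[3.3.1]nonane | C1CCC2CCCC1B2CC[C@@H]1[C@H](CO[Si](C)(C)C(C)(C)C)CC[C@@H]2C(C)(C)[C@H](O[Si](C)(C)C(C)(C)C)CC[C@@]12C | intermediate (not isolated)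
20 | methyl (2Z)-5-{(1R,2R,4aS,6R,8aS)-6-(TBSO)-2-[(TBSO)methyl]-5,5,8a-trimethyldecahydronaphthalen-1-yl}-3-methylpent-2-enoate | COC(=O)/C=C(/C)CC[C@@H]1[C@H](CO[Si](C)(C)C(C)(C)C)CC[C@@H]2C(C)(C)[C@H](O[Si](C)(C)C(C)(C)C)CC[C@@]12C | intermediate
21 | methyl (2Z)-5-[(1R,2R,4aS,6R,8aS)-6-hydroxy-2-(hydroxymethyl)-5,5,8a-trimethyldecahydronaphthalen-1-yl]-3-methylpent-2-enoate | COC(=O)/C=C(/C)CC[C@@H]1[C@H](CO)CC[C@@H]2C(C)(C)[C@H](O)CC[C@@]12C | intermediate
22 | methyl (2Z)-5-[(1R,2R,4aS,6R,8aS)-2-formyl-6-hydroxy-5,5,8a-trimethyldecahydronaphthalen-1-yl]-3-methylpent-2-enoate (8-epimer, axial formyl) | COC(=O)/C=C(/C)CC[C@@H]1[C@H](C=O)CC[C@@H]2C(C)(C)[C@H](O)CC[C@@]12C | intermediate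
23 | methyl (2Z)-5-[(1R,2S,4aS,6R,8aS)-2-formyl-6-hydroxy-5,5,8a-trimethyldecahydronaphthalen-1-yl]-3-methylpent-2-enoate (CNP0188570.1) | COC(=O)/C=C(/C)CC[C@@H]1[C@@H](C=O)CC[C@@H]2C(C)(C)[C@H](O)CC[C@@]12C | target

**Step count**

Total: 16 steps. Longest linear sequence: 15 steps (steps 1–11 and 13–16, from methyl geranate); step 12 is a one-step branch that supplies 18.

**Steps most likely to fail**

Step 9. The cycloaddition at the trisubstituted dienophile may be slow. Lewis-acid-induced E/Z isomerisation of the enal or ionisation of the dienylic silyl ether could then compete. Leakage through the exo transition state is also possible, because the C10 methyl has to sit over the diene in the endo mode. The fallback sets out from 11 and returns at 15, and runs the cycloaddition on the ester without a Lewis acid. Trienoate 11 is heated (toluene, BHT, sealed tube, 180 °C) and should close in the same ester-endo, chair-tether sense to the octalin ester F1. Hydrogenation (H2, Pd/C, EtOAc) then gives the decalin ester F2, reduction with i-Bu2AlH gives the primary alcohol F3, and Dess–Martin periodinane oxidation rejoins the route at aldehyde 15.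

Step 13. Transmetallation of the hindered alkylborane may be slow, so that protodeboronation or base-induced Z to E drift of the iodoenoate competes. The fallback sets out from 16 and returns at 20, and replaces boron by zinc under base-free conditions. Borane 19 is oxidised (NaOH, H2O2) to the primary alcohol F4. An Appel reaction (iodine, PPh3, imidazole, CH2Cl2) converts this into the primary iodide F5. Zinc insertion (Zn, LiCl, THF) gives the alkylzinc iodide F6, which is joined to 18 by Negishi coupling (Pd(PPh3)4, THF, rt) to give 20.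

Step 15. Oxidation of the C3 carbinol may compete, or the hindered axial primary alcohol may stall. The fallback sets out from 20 and returns at 23, and stages the deprotection so that only one hydroxyl is free when the oxidant is present. The primary silyl ether is removed selectively (HF·pyridine, pyridine, THF, 0 °C) to give the C17 alcohol F7. Dess–Martin periodinane gives the axial aldehyde F8, DBU in CH2Cl2 epimerises C8 to the equatorial aldehyde F9, and aqueous HF in MeCN frees the C3 hydroxyl to give 23.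

**Further compounds**

F1 | step 9 | methyl (1R,2R,4aS,6R,8aR)-6-(TBSO)-2-[(TBSO)methyl]-5,5,8a-trimethyl-1,2,4a,5,6,7,8,8a-octahydronaphthalene-1-carboxylate | COC(=O)[C@@H]1[C@H](CO[Si](C)(C)C(C)(C)C)C=C[C@@H]2C(C)(C)[C@H](O[Si](C)(C)C(C)(C)C)CC[C@@]12C
F2 | step 9 | methyl (1R,2R,4aS,6R,8aR)-6-(TBSO)-2-[(TBSO)methyl]-5,5,8a-trimethyldecahydronaphthalene-1-carboxylate | COC(=O)[C@@H]1[C@H](CO[Si](C)(C)C(C)(C)C)CC[C@@H]2C(C)(C)[C@H](O[Si](C)(C)C(C)(C)C)CC[C@@]12C
F3 | step 9 | [(1R,2R,4aS,6R,8aR)-6-(TBSO)-2-[(TBSO)methyl]-5,5,8a-trimethyldecahydronaphthalen-1-yl]methanol | OC[C@@H]1[C@H](CO[Si](C)(C)C(C)(C)C)CC[C@@H]2C(C)(C)[C@H](O[Si](C)(C)C(C)(C)C)CC[C@@]12C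
F4 | step 13 | 2-[(1R,2R,4aS,6R,8aS)-6-(TBSO)-2-[(TBSO)methyl]-5,5,8a-trimethyldecahydronaphthalen-1-yl]ethan-1-ol | OCC[C@@H]1[C@H](CO[Si](C)(C)C(C)(C)C)CC[C@@H]2C(C)(C)[C@H](O[Si](C)(C)C(C)(C)C)CC[C@@]12C
F5 | step 13 | (1R,2R,4aS,6R,8aS)-6-(TBSO)-2-[(TBSO)methyl]-1-(2-iodoethyl)-5,5,8a-trimethyldecahydronaphthalene | ICC[C@@H]1[C@H](CO[Si](C)(C)C(C)(C)C)CC[C@@H]2C(C)(C)[C@H](O[Si](C)(C)C(C)(C)C)CC[C@@]12C
F6 | step 13 | {2-[(1R,2R,4aS,6R,8aS)-6-(TBSO)-2-[(TBSO)methyl]-5,5,8a-trimethyldecahydronaphthalen-1-yl]ethyl}zinc iodide | I[Zn]CC[C@@H]1[C@H](CO[Si](C)(C)C(C)(C)C)CC[C@@H]2C(C)(C)[C@H](O[Si](C)(C)C(C)(C)C)CC[C@@]12C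
F7 | step 15 | methyl (2Z)-5-[(1R,2R,4aS,6R,8aS)-6-(TBSO)-2-(hydroxymethyl)-5,5,8a-trimethyldecahydronaphthalen-1-yl]-3-methylpent-2-enoate | COC(=O)/C=C(/C)CC[C@@H]1[C@H](CO)CC[C@@H]2C(C)(C)[C@H](O[Si](C)(C)C(C)(C)C)CC[C@@]12C
F8 | step 15 | methyl (2Z)-5-[(1R,2R,4aS,6R,8aS)-6-(TBSO)-2-formyl-5,5,8a-trimethyldecahydronaphthalen-1-yl]-3-methylpent-2-enoate | COC(=O)/C=C(/C)CC[C@@H]1[C@H](C=O)CC[C@@H]2C(C)(C)[C@H](O[Si](C)(C)C(C)(C)C)CC[C@@]12C
F9 | step 15 | methyl (2Z)-5-[(1R,2S,4aS,6R,8aS)-6-(TBSO)-2-formyl-5,5,8a-trimethyldecahydronaphthalen-1-yl]-3-methylpent-2-enoate | COC(=O)/C=C(/C)CC[C@@H]1[C@@H](C=O)CC[C@@H]2C(C)(C)[C@H](O[Si](C)(C)C(C)(C)C)CC[C@@]12C
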